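**Plan**

- Retrosynthetic cuts: first the C3 acetate, then the ring bond C1–C6 (alkenylchromium onto aldehyde), then the C(sp)–C(sp2) bond between the bromoalkene carbon and the enyne side chain, and last the side chain at its alkyne–alkene and allyl–alkenyl bonds.
- Enabling feature: with the ring numbered C1 (alkynyl carbon), C2 (=CH), C3 (OAc), C4 (OMe), C5 and C6 (OH), the atoms C6, C5, C4, C3 and C2 are C1 to C5 of L-arabinose with the oxygens already in place, so the single ring of the target needs only the bond C1–C6.
- Forward order: the enyne side chain is built from 2-methylbut-3-yn-2-ol, 2,3-dibromopropene and ethynyltrimethylsilane. L-arabinose becomes a 3-O-methyl, 2,4-bis-silylated dithioacetal whose C5 is turned into a 1,1-dibromoalkene. A trans-selective Sonogashira coupling joins the two, the dithioacetal is opened to the aldehyde, and CrCl2/NiCl2 closes the cyclohexene. Desilylation and a boronate-guided acetylation finish the synthesis.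
- Stereochemistry: C3, C4 and C5 are C4, C3 and C2 of L-arabinose and are never touched. C6 is set in the ring closure under substrate control. The (E) side-chain alkene comes from syn-hydrostannation and the (Z) bromoalkene from the trans-selective coupling.

Key step: step 14

Remark: TBS = tert-butyldimethylsilyl. Open-chain sugar intermediates carry arabinose locants; ring compounds carry the ring locants defined in the plan.

**Route**

Step 1
Reactants: 1 2-methylbut-3-yn-2-ol
Product: 2 (E)-2-methyl-4-(tributylstannyl)but-3-en-2-ol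
Conditions: Bu3SnH, PdCl2(PPh3)2 (cat.), THF, 0 °C to rt
Reagents that add atoms: tributyltin hydride, CCCC[SnH](CCCC)CCCC
Why: Palladium-catalysed syn-hydrostannation of the terminal alkyne places tin on the terminal carbon, away from the tertiary carbinol, and so fixes the (E) alkene.

Step 2
Reactants: 2 (E)-2-methyl-4-(tributylstannyl)but-3-en-2-ol; 3 2,3-dibromopropene
Product: 4 (E)-6-bromo-2-methylhepta-3,6-dien-2-ol
Conditions: Pd2(dba)3 (cat.), AsPh3, THF, 50 °C
Reagents that add atoms: none
Why: Stille coupling through a π-allylpalladium intermediate, in which the allylic C–Br bond ionises far faster than the alkenyl C–Br bond, the symmetric 2-bromoallyl unit can give only one regioisomer and the alkenyl group transfers with retention of the (E) geometry.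

Step 3
Reactants: 4 (E)-6-bromo-2-methylhepta-3,6-dien-2-ol; 5 ethynyltrimethylsilane
Product: 6 (E)-2-methyl-6-methylidene-8-(trimethylsilyl)oct-3-en-7-yn-2-ol
Conditions: Pd(PPh3)4 (cat.), CuI (cat.), Et3N, THF, 45 °C
Reagents that add atoms: none
Why: Sonogashira coupling of the 2-bromo-1-alkene with the copper acetylide; the skipped diene and the free tertiary alcohol are inert to the amine base at this temperature.

Step 4
Reactants: 6 (E)-2-methyl-6-methylidene-8-(trimethylsilyl)oct-3-en-7-yn-2-ol
Product: 7 (E)-2-methyl-6-methylideneoct-3-en-7-yn-2-ol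
Conditions: K2CO3 (cat.), MeOH, 0 °C to rt
Reagents that add atoms: none
Why: Base-catalysed methanolysis of the C(sp)–Si bond (protodesilylation) should free the terminal alkyne without touching the alkenes; the volatile enyne is best kept in solution.

Step 5
Reactants: 8 L-arabinose
Product: 9 methyl β-L-arabinopyranoside
Conditions: MeOH, HCl (cat.), reflux; crystallisation
Reagents that add atoms: methanol, CO
Why: Fischer glycosidation under thermodynamic control gives the pyranosides, of which the β-L anomer with axial methoxy group (anomeric effect) crystallises; the carbinol stereocentres of arabinose are not involved.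

Step 6
Reactants: 9 methyl β-L-arabinopyranoside
Product: 11 methyl 3-O-methyl-β-L-arabinopyranoside, via stannylene acetal 10 (not isolated)
Conditions: Bu2SnO, MeOH, reflux, then evaporation; MeI, CsF, DMF, rt to 40 °C
Reagents that add atoms: iodomethane, CI
Why: Stannylene-acetal alkylation: the tin acetal forms on the cis-3,4-diol and raises the nucleophilicity of the equatorial O3, so methylation should occur there and leave O2 and O4 free.

Step 7
Reactants: 11 methyl 3-O-methyl-β-L-arabinopyranoside
Product: 12 3-O-methyl-L-arabinose diethyl dithioacetal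
Conditions: EtSH, conc. HCl, 0 °C to rt
Reagents that add atoms: ethanethiol, CCS
Why: Acid-catalysed mercaptolysis opens the glycoside to the acyclic dithioacetal, which masks C1 and frees the C5 hydroxyl; the methyl ether and the three stereocentres are stable to these conditions.

Step 8
Reactants: 12 3-O-methyl-L-arabinose diethyl dithioacetal
Product: 13 2,4,5-tri-O-TBS-3-O-methyl-L-arabinose diethyl dithioacetal
Conditions: TBSOTf, 2,6-lutidine, CH2Cl2, −20 to 0 °C
Reagents that add atoms: tert-butyldimethylsilyl trifluoromethanesulfonate, CC(C)(C)[Si](C)(C)OS(=O)(=O)C(F)(F)F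
Why: Exhaustive silylation with a silyl triflate and a hindered base covers the hindered secondary hydroxyls as well as the primary one.

Step 9
Reactants: 13 2,4,5-tri-O-TBS-3-O-methyl-L-arabinose diethyl dithioacetal
Product: 14 2,4-di-O-TBS-3-O-methyl-L-arabinose diethyl dithioacetal
Conditions: HF·pyridine, pyridine, THF, 0 °C
Reagents that add atoms: none
Why: Selective desilylation, since buffered fluoride cleaves the unhindered primary silyl ether much faster than the two flanked secondary ones, and the acidic medium prevents silyl migration.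

Step 10
Reactants: 14 2,4-di-O-TBS-3-O-methyl-L-arabinose diethyl dithioacetal
Product: 15 2,4-di-O-TBS-3-O-methyl-L-arabino-pentodialdose 1-(diethyl dithioacetal)
Conditions: SO3·pyridine, DMSO, iPr2NEt, CH2Cl2, 0 °C
Reagents that add atoms: none
Why: Parikh–Doering oxidation, in which activated DMSO oxidises the primary alcohol but not the dithioacetal sulfur, and the α-silyloxy aldehyde should not epimerise at 0 °C if used crude.

Step 11
Reactants: 15 2,4-di-O-TBS-3-O-methyl-L-arabino-pentodialdose 1-(diethyl dithioacetal)
Product: 16 6,6-dibromo-5,6-dideoxy-2,4-di-O-TBS-3-O-methyl-L-arabino-hex-5-enose diethyl dithioacetal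
Conditions: CBr4, PPh3, Zn, CH2Cl2, 0 °C to rt
Reagents that add atoms: carbon tetrabromide, BrC(Br)(Br)Br
Why: Corey–Fuchs dibromo-olefination, a Wittig reaction of the dibromomethylidene ylide formed in the flask, proceeds under near-neutral conditions that spare the silyl ethers, the dithioacetal and the adjacent stereocentre.

Step 12
Reactants: 16 6,6-dibromo-5,6-dideoxy-2,4-di-O-TBS-3-O-methyl-L-arabino-hex-5-enose diethyl dithioacetal; 7 (E)-2-methyl-6-methylideneoct-3-en-7-yn-2-ol
Product: 17 (Z)-bromoenyne dithioacetal (alkynyl group of 7 trans to C4; remaining Br cis to C4)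
Conditions: PdCl2(dppf) (cat.), CuI (cat.), iPr2NH, toluene, rt; 7 added slowly (1 equiv)
Reagents that add atoms: none
Why: Trans-selective Sonogashira coupling of a 1,1-dibromoalkene: zerovalent palladium inserts into the less hindered C–Br bond trans to the branched chain, so the bromine that remains is cis to C4, and one equivalent of alkyne at room temperature should hold the reaction at mono-coupling.

Step 13
Reactants: 17 (Z)-bromoenyne dithioacetal
Product: 18 (2R,3S,4S,5Z,11E)-6-bromo-2,4-bis(tert-butyldimethylsilyloxy)-13-hydroxy-3-methoxy-13-methyl-9-methylidenetetradeca-5,11-dien-7-ynal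
Conditions: I2, NaHCO3, acetone/H2O, 0 °C; used crude at once
Reagents that add atoms: water, O
Why: Iodine-promoted oxidative hydrolysis of the dithioacetal under bicarbonate buffer is fast at 0 °C, which should spare the electron-poor enyne and the silyl ethers and avoid epimerisation or methoxide loss from the α-silyloxy β-methoxy aldehyde.

Step 14
Reactants: 18 (2R,3S,4S,5Z,11E)-6-bromo-2,4-bis(tert-butyldimethylsilyloxy)-13-hydroxy-3-methoxy-13-methyl-9-methylidenetetradeca-5,11-dien-7-ynal
Product: 20 bis-TBS cyclohexenol (C3 and C5 OTBS; C6 OH cis to the C5 oxygen), via alkenylchromium dichloride 19 (not isolated)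
Conditions: CrCl2 (excess), NiCl2 (cat.), degassed DMF, rt, high dilution; aqueous serine work-up
Reagents that add atoms: none
Why: Zerovalent nickel, generated from NiCl2 by CrCl2, inserts into the alkenyl C–Br bond with retention of geometry and passes the alkenyl group to trivalent chromium, and the alkenylchromium dichloride 19 adds to the aldehyde; this is an intramolecular Nozaki–Hiyama–Kishi reaction, the closest known type being the closure of sugar-derived haloalkenyl aldehydes to carbasugar cyclohexenols. The ring closes by C1–C6 bond formation in a 6-exo-trig attack on the carbonyl with the C1=C2 bond ending endocyclic, which the (Z) geometry allows because chromium sits cis to the chain. The new C6 stereocentre is under substrate control: in the half-chair transition state the trans C4 methoxy and C5 silyloxy groups should stand diaxial, the C3 silyloxy group pseudoequatorial, and the chromium-bound carbonyl oxygen near the alkenyl plane, so the C6 oxygen should end cis to the C5 oxygen. The step needs selectivity for the C–Br bond and for the aldehyde, which the halide-specific nickel insertion and the low basicity of organochromium reagents secure in the presence of the enyne, the skipped diene, the silyl ethers and the free tertiary alcohol; high dilution keeps the addition intramolecular.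

Step 15
Reactants: 20 bis-TBS cyclohexenol
Product: 21 (3S,4S,5S,6S)-1-[(E)-7-hydroxy-7-methyl-3-methylideneoct-5-en-1-yn-1-yl]-4-methoxycyclohex-1-ene-3,5,6-triol
Conditions: Bu4NF, THF, 0 °C to rt
Reagents that add atoms: none
Why: Fluoride-mediated desilylation, driven by the Si–F bond, removes both secondary silyl ethers; the molecule has no ester or other base-labile group at this stage.

Step 16
Reactants: 21 (3S,4S,5S,6S)-1-[(E)-7-hydroxy-7-methyl-3-methylideneoct-5-en-1-yn-1-yl]-4-methoxycyclohex-1-ene-3,5,6-triol
Product: 24 target CNP0546270.2, via phenylboronate 22 (not isolated), via acetylated phenylboronate 23 (not isolated)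
Conditions: PhB(OH)2 (1.05 equiv), MgSO4, pyridine, rt; Ac2O, 0 °C to rt; pinacol, CH2Cl2/MeOH, rt
Reagents that add atoms: acetic anhydride, CC(=O)OC(C)=O
Why: Transient boronate protection followed by acylation: phenylboronic acid condenses only with the cis C5/C6 diol, Ac2O/pyridine then acetylates the remaining secondary C3 hydroxyl but not the tertiary one, and pinacol transesterification frees the diol without acid that could ionise the tertiary allylic alcohol, while the acetate cannot migrate because its neighbour C4 carries the methyl ether.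

**Compound list**

1 | 2-methylbut-3-yn-2-ol | CC(C)(O)C#C | starting material
2 | (E)-2-methyl-4-(tributylstannyl)but-3-en-2-ol | CCCC[Sn](CCCC)(CCCC)/C=C/C(C)(C)O | intermediate
3 | 2,3-dibromopropene | C=C(Br)CBr | starting material
4 | (E)-6-bromo-2-methylhepta-3,6-dien-2-ol | C=C(Br)C/C=C/C(C)(C)O | intermediate
5 | ethynyltrimethylsilane | C#C[Si](C)(C)C | starting material
6 | (E)-2-methyl-6-methylidene-8-(trimethylsilyl)oct-3-en-7-yn-2-ol | C=C(C#C[Si](C)(C)C)C/C=C/C(C)(C)O | intermediate
7 | (E)-2-methyl-6-methylideneoct-3-en-7-yn-2-ol | C=C(C#C)C/C=C/C(C)(C)O | intermediate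
8 | L-arabinose | O=C[C@H](O)[C@@H](O)[C@@H](O)CO | starting material
9 | methyl β-L-arabinopyranoside | CO[C@H]1OC[C@H](O)[C@H](O)[C@H]1O | intermediate
10 | methyl 3,4-O-dibutylstannylene-β-L-arabinopyranoside (formed in the flask) | CO[C@H]1OC[C@@H]2O[Sn](CCCC)(CCCC)O[C@@H]2[C@H]1O | intermediate
11 | methyl 3-O-methyl-β-L-arabinopyranoside | CO[C@H]1OC[C@H](O)[C@H](OC)[C@H]1O | intermediate
12 | 3-O-methyl-L-arabinose diethyl dithioacetal | CCSC(SCC)[C@H](O)[C@@H](OC)[C@@H](O)CO | intermediate
13 | 2,4,5-tri-O-(tert-butyldimethylsilyl)-3-O-methyl-L-arabinose diethyl dithioacetal | CCSC(SCC)[C@H](O[Si](C)(C)C(C)(C)C)[C@@H](OC)[C@@H](O[Si](C)(C)C(C)(C)C)CO[Si](C)(C)C(C)(C)C | intermediate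
14 | 2,4-di-O-(tert-butyldimethylsilyl)-3-O-methyl-L-arabinose diethyl dithioacetal (free 5-OH) | CCSC(SCC)[C@H](O[Si](C)(C)C(C)(C)C)[C@@H](OC)[C@@H](O[Si](C)(C)C(C)(C)C)CO | intermediate
15 | 2,4-di-O-(tert-butyldimethylsilyl)-3-O-methyl-L-arabino-pentodialdose 1-(diethyl dithioacetal) (C5 aldehyde) | CCSC(SCC)[C@H](O[Si](C)(C)C(C)(C)C)[C@@H](OC)[C@@H](O[Si](C)(C)C(C)(C)C)C=O | intermediate
16 | 6,6-dibromo-5,6-dideoxy-2,4-di-O-(tert-butyldimethylsilyl)-3-O-methyl-L-arabino-hex-5-enose diethyl dithioacetal | CCSC(SCC)[C@H](O[Si](C)(C)C(C)(C)C)[C@@H](OC)[C@@H](O[Si](C)(C)C(C)(C)C)C=C(Br)Br | intermediate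
17 | (Z)-bromoenyne dithioacetal: 14 in which C5 is the CH of a (Z)-CH=C(Br)–C≡C–C(=CH2)–CH2–CH=CH–C(CH3)2OH unit, Br cis to C4, side-chain alkene (E) | CCSC(SCC)[C@H](O[Si](C)(C)C(C)(C)C)[C@@H](OC)[C@@H](O[Si](C)(C)C(C)(C)C)/C=C(\Br)C#CC(=C)C/C=C/C(C)(C)O | intermediate
18 | (2R,3S,4S,5Z,11E)-6-bromo-2,4-bis(tert-butyldimethylsilyloxy)-13-hydroxy-3-methoxy-13-methyl-9-methylidenetetradeca-5,11-dien-7-ynal | O=C[C@H](O[Si](C)(C)C(C)(C)C)[C@@H](OC)[C@@H](O[Si](C)(C)C(C)(C)C)/C=C(\Br)C#CC(=C)C/C=C/C(C)(C)O | intermediate
19 | alkenylchromium dichloride of 18 (trivalent chromium in place of bromine, same alkene geometry; formed in the flask) | O=C[C@H](O[Si](C)(C)C(C)(C)C)[C@@H](OC)[C@@H](O[Si](C)(C)C(C)(C)C)/C=C(\[Cr](Cl)Cl)C#CC(=C)C/C=C/C(C)(C)O | intermediate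
20 | (3S,4S,5S,6S)-3,5-bis(tert-butyldimethylsilyloxy)-1-[(E)-7-hydroxy-7-methyl-3-methylideneoct-5-en-1-yn-1-yl]-4-methoxycyclohex-1-en-6-ol (C3-O and C4-O cis, C5-O and C6-O cis, C4-O and C5-O trans) | C=C(C#CC1=C[C@H](O[Si](C)(C)C(C)(C)C)[C@H](OC)[C@@H](O[Si](C)(C)C(C)(C)C)[C@H]1O)C/C=C/C(C)(C)O | intermediate
21 | (3S,4S,5S,6S)-1-[(E)-7-hydroxy-7-methyl-3-methylideneoct-5-en-1-yn-1-yl]-4-methoxycyclohex-1-ene-3,5,6-triol | C=C(C#CC1=C[C@H](O)[C@H](OC)[C@@H](O)[C@H]1O)C/C=C/C(C)(C)O | intermediate
22 | 5,6-O-phenylboronate of 21 (cyclic boronic ester on the cis C5/C6 diol; formed in the flask) | C=C(C#CC1=C[C@H](O)[C@H](OC)[C@H]2OB(c3ccccc3)O[C@@H]12)C/C=C/C(C)(C)O | intermediate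
23 | 3-O-acetyl-5,6-O-phenylboronate of 21 (formed in the flask) | C=C(C#CC1=C[C@H](OC(C)=O)[C@H](OC)[C@H]2OB(c3ccccc3)O[C@@H]12)C/C=C/C(C)(C)O | intermediate
24 | CNP0546270.2: (3S,4R,5S,6S)-5,6-dihydroxy-1-[(E)-7-hydroxy-7-methyl-3-methylideneoct-5-en-1-yn-1-yl]-4-methoxycyclohex-1-en-3-yl acetate | C=C(C#CC1=C[C@H](OC(C)=O)[C@H](OC)[C@@H](O)[C@H]1O)C/C=C/C(C)(C)O | target

**Step count and risks**

Total steps: 16. Longest linear sequence: 12 steps (steps 5 to 16, from L-arabinose 8 to 24); the side chain (steps 1 to 4) enters at step 12.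

Steps most likely to fail:

1. Step 14. The addition to the aldehyde may show poor facial selectivity at C6; protodebromination may also compete with ring closure. The fallback sets the C6 stereocentre by ketone reduction instead of by the C–C bond formation. It sets out from 18 and comes back at 20. The closure is run as in step 14 and the alcohol mixture, 20 together with its C6 epimer F1, is oxidised with Dess–Martin periodinane/NaHCO3 (CH2Cl2, 0 °C) to the cross-conjugated enone F2. Luche reduction (NaBH4, CeCl3·7H2O, MeOH, −78 °C) should then deliver hydride to the carbonyl anti to the axial C5 silyloxy group and give 20.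

2. Step 12. The coupling may run on to a second alkynylation at the cis C–Br bond, lose trans selectivity, or consume the four-step enyne 7 by oxidative dimerisation. The fallback changes the order of fragment union and brings the side chain in late as the stable bromodiene 4. It sets out from 16 and comes back at 20. Compound 16 is coupled under the step 12 conditions with ethynyltrimethylsilane 5 to the silylated (Z)-bromoenyne dithioacetal F3. I2/NaHCO3 gives the aldehyde F4, and CrCl2/NiCl2 closure gives the silylalkynyl cyclohexenol F5. K2CO3/MeOH frees the terminal alkyne F6, and Sonogashira coupling of F6 with 4 (Pd(PPh3)4, CuI, Et3N, THF) gives 20.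

3. Step 16. Boronate formation may be incomplete or the boronate may be lost during acylation, so that acetylation spreads to C5 or C6; the boronate may also be reluctant to release. The fallback replaces the transient boronate by an isolable acetal. It sets out from 21 and comes back at 24. 2,2-Dimethoxypropane with pyridinium p-toluenesulfonate (acetone, rt) gives the 5,6-O-isopropylidene acetal F7. Ac2O/pyridine gives its C3 acetate F8, and mild hydrolysis (aqueous acetic acid, rt to 40 °C, followed closely to protect the tertiary allylic alcohol) gives 24.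

**Further compounds**

F1 | step 14 | C6 epimer of 20 (C6 OH trans to the C5 oxygen) | C=C(C#CC1=C[C@H](O[Si](C)(C)C(C)(C)C)[C@H](OC)[C@@H](O[Si](C)(C)C(C)(C)C)[C@@H]1O)C/C=C/C(C)(C)O
F2 | step 14 | cross-conjugated enone (C6 ketone of 20) | C=C(C#CC1=C[C@H](O[Si](C)(C)C(C)(C)C)[C@H](OC)[C@@H](O[Si](C)(C)C(C)(C)C)C1=O)C/C=C/C(C)(C)O
F3 | step 12 | silylated (Z)-bromoenyne dithioacetal (trimethylsilylethynyl group trans to C4) | CCSC(SCC)[C@H](O[Si](C)(C)C(C)(C)C)[C@@H](OC)[C@@H](O[Si](C)(C)C(C)(C)C)/C=C(\Br)C#C[Si](C)(C)C
F4 | step 12 | silylated (Z)-bromoenyne aldehyde | O=C[C@H](O[Si](C)(C)C(C)(C)C)[C@@H](OC)[C@@H](O[Si](C)(C)C(C)(C)C)/C=C(\Br)C#C[Si](C)(C)C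
F5 | step 12 | silylalkynyl cyclohexenol (20 with trimethylsilylethynyl in place of the side chain) | C[Si](C)(C)C#CC1=C[C@H](O[Si](C)(C)C(C)(C)C)[C@H](OC)[C@@H](O[Si](C)(C)C(C)(C)C)[C@H]1O
F6 | step 12 | ethynyl cyclohexenol (terminal alkyne) | C#CC1=C[C@H](O[Si](C)(C)C(C)(C)C)[C@H](OC)[C@@H](O[Si](C)(C)C(C)(C)C)[C@H]1O
F7 | step 16 | 5,6-O-isopropylidene acetal of 21 | C=C(C#CC1=C[C@H](O)[C@H](OC)[C@H]2OC(C)(C)O[C@@H]12)C/C=C/C(C)(C)O
F8 | step 16 | 3-O-acetyl-5,6-O-isopropylidene acetal of 21 | C=C(C#CC1=C[C@H](OC(C)=O)[C@H](OC)[C@H]2OC(C)(C)O[C@@H]12)C/C=C/C(C)(C)O
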